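## Structural features

Spiropreussione B contains a 9-hydroxyphenalen-1-one (ring A: C1(=O), C2=C3, C3a, C9b, C9a; ring B: the central benzene ring C3a–C6a/C9b; ring C: the phenol ring C6a–C9a/C9b), a vinylogous acid whose two oxygens exchange roles by tautomerism. A five-membered carbocycle (ring D: C5, C6, C10, C11, C15; locants 10–15 are used here for the non-phenalenone carbons) is fused across C5–C6 of ring B. In it C10, on the more hindered C6, is the spiro carbon of the naphtho[1,8-de][1,3]dioxine ketal of naphthalene-1,8-diol, C11 is a methine and C15, on C5, is a tertiary carbinol. C11 and C15 also belong to a cyclopent-2-enone (ring E: C11, C12(=O), C13=C14, C15), so rings D and E form a cis-fused diquinane. The stereocentres C11 (S) and C15 (R) are neighbours; only the cis fusion is attainable, so the configuration of the quaternary C15 is the single independent element and cannot be corrected once set. Fragile groups are the aryl ketal (β to the C12 ketone, opened by acid or by β-elimination from a C11 enol or enolate), the tertiary benzylic and allylic alcohol, the enone of ring E, and phenalenone positions C9 and C6, where an alkoxy group or a halogen is displaced by nucleophiles. The real difficulty is to place ketal and carbinol on C6 and C5 without regiochemical ambiguity and to create C15 as one enantiomer beside the ketal. The key step exploits that C15 is the carbonyl carbon of an indan-1-one (ring D) and, once that ketone is held as an enol ether towards C11, the oxygenated terminus of the pentadienyl cation C15–C11–C12–C13–C14, whose five carbons are exactly ring E.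

## Logic of the disconnections

**26 ⇒ 25.** Cut: the O–CH2Ph bond on the C15 oxygen and the O–CH3 bond on the C9 oxygen. Both ethers answer to one boron halide, so a single operation frees the alcohol and the vinylogous acid. Because free 26 is a tautomeric pair, the position of the methyl group has no consequence. Demand: the Lewis acid must spare the ketal and must not ionise C15.

**25 ⇒ 23.** Cut: C14–C15, the ring E bond between the oxygenated carbon and the alkene. This removes ring E and both stereocentres and leads to an achiral dienone. Demand: a chiral acid must control the sense of conrotation although the oxygen on C15 stabilises the open cation. Two substituents of 23 are chosen for this reason: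
- C14 carries SiMe3, so the alkene reacts at its ipso carbon, the cyclised cation is β-silyl-stabilised and termination is fast.
- The C15 oxygen carries benzyl. An allyl group there could undergo an acid-promoted [3,3] shift to C11 and would be slow to leave from a tertiary ether; a free hydroxyl could add to the enone or push out an aryloxy group of the ketal.

**23 ⇒ 22.** Cut: the O–CH2Ph bond. Reason: 22 is an acidic β-diketone that can be O-alkylated under neutral conditions. Gain: the enol ether is made from the compound that the ring D closure delivers. Demand: alkylation on the ring oxygen, not on the C12 oxygen or on C11.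

**22 ⇒ 21.** Cut: C11–C15, which opens ring D. Reason: an ester on C5 and a ketone enolate on the C6 side chain are ortho, and the β-diketone arrives with its complete acyl arm, so no separate acylation with an acryloyl electrophile is needed. Gain: the tetracyclic core falls back to a phenalenone with two side chains. Demand: the C11 enolate must acylate faster than it expels an aryloxide.

**21 ⇒ 18 + 19.** Cut: both C10–O bonds. Reason: double conjugate addition to an ynone puts the ketal on the alkyne carbon attached to C6, so its position is fixed by construction and not by selection between two carbonyls. Gain: 19 is separated. Demand: the second addition must succeed at a congested carbon and the β-silyl enone must stay inert.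

**18 ⇒ 17 ⇒ 12 + 16.** Adjust the oxidation level at C12, then cut C6–C10 (aryl–alkynyl). Reason: the C6–Cl bond of 12 is activated by the ortho ester and by conjugation with C1=O. Gain: a five-carbon arm and a simple phenalenone ester. Demand: coupling must outrun nucleophilic displacement of the chloride.

**16 ⇒ 14 + 15; 14 ⇒ 13.** Cut: C11–C12 (acetylide to aldehyde), then a C–H oxidation. Gain: purchasable three- and two-carbon pieces. Demand: 1,2-addition only.

**12 ⇒ 11 ⇒ 9.** Remove the C2=C3 unsaturation, then cut C1–C9a (ring A). Reason: C9a is ortho to the methoxy group and peri to the side chain, so a nitrile-derived acylium equivalent closes there. Gain: ring A is removed. Demand: closure at C9a, not at C4.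

**9 ⇒ 7 + 8.** Cut: C3–C3a (aryl–alkyl). Reason: an aryl triflate at C3a couples with a functionalised alkylzinc. Demand: the triflate reacts, the chloride does not.

**7 ⇒ 6 ⇒ 4.** Cut: O–S and C6–Cl. Reason: one hydroxyl serves twice, first directing chlorination to its para position (the future C6), then becoming the leaving group at C3a. Demand: para selectivity over the ortho position and the methoxy ring.

**4 ⇒ 5 ⇒ 3 ⇒ 1 + 2.** Cut ring B at C3a–C9b (acyl to arene) and at C5=C6 (aldehyde carbon to succinate α-carbon). Reason: the Stobbe benzannulation sets ester (C5) and oxygen (C3a) 1,3 to each other and leaves C6 and C9a free. Gain: two commodity chemicals. Demand: the E half-ester and closure at the position meta to the methoxy group.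

## Other disconnections considered

Alternative 1: The cut is made at the C15–O bond and, formally, at C11–H. Both ring-fusion atoms are traced back to the tetrasubstituted C11=C15 alkene of the flat allylic alcohol A1, whose only stereocentre is the secondary carbinol at the future C12. Forward, VO(acac)2 and tert-butyl hydroperoxide would deliver oxygen to the face syn to that hydroxyl and give epoxy alcohol A2. Oxidation at C12, reductive cleavage of the C11–O bond (for example with SmI2) and introduction of C13=C14 would follow.
- In favour: the absolute configuration would come from an asymmetric carbonyl reduction that sets the carbinol of A1, and the C15–O bond is made without a cation beside the ketal. On predictability of the stereochemical outcome this plan is the better one.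
- Against: the C11=C15 alkene is an electron-rich indene-type alkene next to the ketal, so the oxirane of A2 is prone to Lewis-acid opening and semipinacol shift. A2 still stands at the 2-methoxynaphthalene level, so ring A would have to be annulated on a compound carrying ketal, tertiary alcohol and enone.
- Comparison: in structure it creates three stereocentres to keep two, whereas the electrocyclisation creates exactly two. In mechanism, substrate direction is equal in rigour to conrotation and needs no chiral counter-ion. In step economy it is inferior: several operations and the whole ring A annulation follow its key step, against one deprotection after step 16.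

Alternative 2: The cut runs through ring C (C6a–C9b and C9–C9a) and returns ring B to a non-aromatic state. Furyl dienynone A3 carries a 2-furyl group on C6 of a cyclopentene (the later ring D, C5=C6) and, on C5, a Z-enyne arm ending in an acetyl ynone. Forward, the furan would add across the tethered alkyne, the oxygen bridge would open at C6a and proton loss at C9 would aromatise rings B and C to acetyl naphthol A4. Desilylation, oxidation and aldol condensation would then close ring A.
- In favour: aromatisation of two rings drives the step, and the tether places the C9 oxygen and the C9a acyl group. The C9 hydroxyl is born free, and no Friedel–Crafts or superacid step is needed. On these points it is better than the chosen plan.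
- Against: the key step makes no stereocentre, so the diquinane with C11 and C15 must already be present as one enantiomer in A3. A3 combines an ynone, an enone, a tertiary allylic alcohol and a cyclopentadiene-like triene; heating invites dehydration towards a fulvene and intermolecular Michael or Diels–Alder pathways.
- Comparison: in structure it is more convergent for rings A–C but leaves rings D and E unsolved. In mechanism a reagent-free thermal cycloaddition is equal to the electrocyclisation in orbital control. In step economy three operations follow A4 against one after 25, and A3 is unlikely to need fewer steps than 23.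

Alternative 3: The cut removes C5–C6 (ring D) and C3a–C4 (ring B) together. Dienyne A5 joins a methoxy-tetralone ring with an exocyclic methylene at C3a and a 1-arylvinyl group (C6=CH2) on the ketal carbon C10 to a cyclopentenone with an ethynyl group (C5≡C4) on the silylated carbinol C15. Forward, a second-generation Grubbs catalyst would link alkyne and arylvinyl group by ring-closing enyne metathesis, and the vinyl carbene at C4 would close on the C3a methylene, giving ring B as an arene in A6.
- In favour: two rings, one aromatic, arise in one catalytic step under neutral conditions. In functional-group tolerance this is equal to or better than a strong-acid cyclisation, and the fragment union is highly convergent.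
- Against: both stereocentres must be built beforehand, as a quaternary propargylic carbinol next to a carbon bearing the fully substituted ketal. The carbene must engage two 1,1-disubstituted alkenes, one of them neopentyl, and the order of events is not secured. A6 is at the 2,3-dihydro level, so dehydrogenation, desilylation and O-demethylation remain.
- Comparison: in structure it builds rings B and D late but not the stereocentres. In mechanism a carbene cascade is more sensitive to crowding at C10 than the electrocyclisation, which forms its bond away from C10. In step economy three steps follow A6 against one after 25.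

Key step: step 16

Assumption: 2-cyanoethylzinc bromide (8), (E)-3-(trimethylsilyl)prop-2-en-1-ol (13) and ethynylmagnesium bromide (15) are taken as purchasable reagents (8 and 15 as THF solutions).
Assumption: the sense of induction of the phosphoramide in step 16 cannot be assigned beforehand; the catalyst enantiomer found to deliver 25 is to be used.
Remark: 22 is a tautomeric β-diketone and is written as its endocyclic enol; 16 and 17 are racemic at a carbinol that step 12 oxidises.

## Route

Step 1
Reactants: 1 4-methoxybenzaldehyde; 2 dimethyl succinate
Product: 3 (E)-3-(methoxycarbonyl)-4-(4-methoxyphenyl)but-3-enoic acid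
Conditions: NaOMe, MeOH, reflux; then aq. HCl
Reagents that add atoms: none
Why: Stobbe condensation: the succinate enolate adds to the aldehyde, the aldolate lactonises and the lactone opens by E1cB, which leaves the free acid on the CH2 arm and the aryl group cis to that arm (E alkene), as the ring closure requires.

Step 2
Reactants: 3 (E)-3-(methoxycarbonyl)-4-(4-methoxyphenyl)but-3-enoic acid
Product: 5 methyl 4-acetoxy-6-methoxy-2-naphthoate, via naphthol 4 (not isolated)
Conditions: Ac2O, NaOAc, 140 °C
Reagents that add atoms: acetic anhydride, CC(=O)OC(C)=O
Why: Benzannulation of a Stobbe half-ester: the mixed anhydride closes onto the arene position ortho to the alkenyl group (both ortho positions are equivalent), the product aromatises to naphthol 4 and is acetylated in the flask.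

Step 3
Reactants: 5 methyl 4-acetoxy-6-methoxy-2-naphthoate
Product: 4 methyl 4-hydroxy-6-methoxy-2-naphthoate
Conditions: K2CO3 (cat.), MeOH, 0 °C to rt
Reagents that add atoms: none
Why: Base-catalysed methanolysis of the aryl acetate; the methyl ester is degenerate towards methanol and survives.

Step 4
Reactants: 4 methyl 4-hydroxy-6-methoxy-2-naphthoate
Product: 6 methyl 1-chloro-4-hydroxy-6-methoxy-2-naphthoate
Conditions: NCS (1.0 equiv), MeCN, 0 °C to rt
Reagents that add atoms: N-chlorosuccinimide, ClN1C(=O)CCC1=O
Why: Electrophilic aromatic chlorination: the free 1-naphthol-type hydroxyl directs to its para position C1, an α-position that should be more reactive than the ortho position C3 or the methoxy-activated C5; this chlorine later marks C6 of the phenalenone.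

Step 5
Reactants: 6 methyl 1-chloro-4-hydroxy-6-methoxy-2-naphthoate
Product: 7 methyl 1-chloro-6-methoxy-4-(trifluoromethanesulfonyloxy)-2-naphthoate
Conditions: Tf2O, pyridine, CH2Cl2, 0 °C
Reagents that add atoms: trifluoromethanesulfonic anhydride, O=S(=O)(OS(=O)(=O)C(F)(F)F)C(F)(F)F
Why: O-Sulfonylation of the naphthol turns the directing hydroxyl into the leaving group for carbon–carbon coupling.

Step 6
Reactants: 7 methyl 1-chloro-6-methoxy-4-(trifluoromethanesulfonyloxy)-2-naphthoate; 8 2-cyanoethylzinc bromide
Product: 9 methyl 1-chloro-4-(2-cyanoethyl)-6-methoxy-2-naphthoate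
Conditions: Pd(dppf)Cl2 (5 mol %), THF, 60 °C
Reagents that add atoms: none
Why: Negishi coupling: with a bisphosphine ligand palladium inserts into the aryl triflate much faster than into the hindered aryl chloride, and the functionalised alkylzinc should transfer the three-carbon nitrile arm without β-hydride loss.

Step 7
Reactants: 9 methyl 1-chloro-4-(2-cyanoethyl)-6-methoxy-2-naphthoate
Product: 11 methyl 6-chloro-9-methoxy-1-oxo-2,3-dihydro-1H-phenalene-5-carboxylate, via ketiminium triflate 10 (not isolated)
Conditions: TfOH, CH2Cl2, 0 °C to rt; then H2O
Reagents that add atoms: water, O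
Why: Intramolecular Houben–Hoesch acylation: the protonated nitrile attacks the carbon ortho to the methoxy group and peri to the side chain (six-membered ring A) rather than the ester-deactivated ortho carbon, and water hydrolyses ketiminium 10 to the ketone.

Step 8
Reactants: 11 methyl 6-chloro-9-methoxy-1-oxo-2,3-dihydro-1H-phenalene-5-carboxylate
Product: 12 methyl 6-chloro-9-methoxy-1-oxo-1H-phenalene-5-carboxylate
Conditions: DDQ, 1,4-dioxane, 100 °C
Reagents that add atoms: none
Why: Quinone dehydrogenation (hydride abstraction from benzylic C3, proton loss from C2), driven by formation of the phenalenone π-system.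

Step 9
Reactants: 13 (E)-3-(trimethylsilyl)prop-2-en-1-ol
Product: 14 (E)-3-(trimethylsilyl)prop-2-enal
Conditions: MnO2, CH2Cl2, rt
Reagents that add atoms: none
Why: Allylic alcohol oxidation on MnO2, which leaves the E-vinylsilane untouched.

Step 10
Reactants: 14 (E)-3-(trimethylsilyl)prop-2-enal; 15 ethynylmagnesium bromide
Product: 16 rac-(E)-1-(trimethylsilyl)pent-1-en-4-yn-3-ol
Conditions: THF, −78 to 0 °C; then aq. NH4Cl
Reagents that add atoms: none
Why: Grignard 1,2-addition to the enal, the silyl group shielding the β-carbon; the racemic carbinol is oxidised in step 12.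

Step 11
Reactants: 12 methyl 6-chloro-9-methoxy-1-oxo-1H-phenalene-5-carboxylate; 16 rac-(E)-1-(trimethylsilyl)pent-1-en-4-yn-3-ol
Product: 17 methyl 6-[(E)-3-hydroxy-5-(trimethylsilyl)pent-4-en-1-yn-1-yl]-9-methoxy-1-oxo-1H-phenalene-5-carboxylate (racemic)
Conditions: Pd(PPh3)2Cl2 (5 mol %), CuI (10 mol %), Et3N, THF, 50 °C
Reagents that add atoms: none
Why: Sonogashira coupling: the C6–Cl bond is activated for oxidative addition by the ortho ester and by conjugation with the C1 carbonyl (a vinylogous acyl chloride), and a tertiary amine base avoids displacement of chloride or of the C9 methoxy group.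

Step 12
Reactants: 17 methyl 6-[(E)-3-hydroxy-5-(trimethylsilyl)pent-4-en-1-yn-1-yl]-9-methoxy-1-oxo-1H-phenalene-5-carboxylate
Product: 18 methyl 9-methoxy-1-oxo-6-[(E)-3-oxo-5-(trimethylsilyl)pent-4-en-1-yn-1-yl]-1H-phenalene-5-carboxylate
Conditions: MnO2, CH2Cl2, rt
Reagents that add atoms: none
Why: MnO2 oxidation of a doubly activated (propargylic and allylic) alcohol to the cross-conjugated ynone.

Step 13
Reactants: 18 methyl 9-methoxy-1-oxo-6-[(E)-3-oxo-5-(trimethylsilyl)pent-4-en-1-yn-1-yl]-1H-phenalene-5-carboxylate; 19 naphthalene-1,8-diol
Product: 21 methyl 9-methoxy-1-oxo-6-{2-[(E)-2-oxo-4-(trimethylsilyl)but-3-en-1-yl]naphtho[1,8-de][1,3]dioxin-2-yl}-1H-phenalene-5-carboxylate, via aryl enol ether 20 (not isolated)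
Conditions: K2CO3 (0.3 equiv), MeCN, rt
Reagents that add atoms: none
Why: Double oxa-Michael addition of a bis-phenol to an ynone: the first aryloxide adds at the alkyne carbon on C6 to give enol ether 20 and the second closes the six-membered dioxine onto the same carbon (6-exo-trig), which fixes the ketal at C10; the β-silyl enone is too hindered to compete.

Step 14
Reactants: 21 methyl 9-methoxy-1-oxo-6-{2-[(E)-2-oxo-4-(trimethylsilyl)but-3-en-1-yl]naphtho[1,8-de][1,3]dioxin-2-yl}-1H-phenalene-5-carboxylate
Product: 22 2-[(E)-3-(trimethylsilyl)acryloyl]-3-hydroxyindene spiro-ketal fused to 9-methoxyphenalen-1-one (indene C1 = spiro carbon C10 on phenalenone C6, indene C3 = C15 on phenalenone C5; enol form of the β-diketone)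
Conditions: LiN(SiMe3)2 (2.2 equiv), THF, −78 to 0 °C; then AcOH
Reagents that add atoms: none
Why: Intramolecular Claisen (Dieckmann-type) condensation: the C11 ketone enolate acylates the neighbouring methyl ester through a five-membered transition state and deprotonation of the β-diketone drives it; low temperature and the intramolecular acyl trap should outrun β-elimination of aryloxide.

Step 15
Reactants: 22 2-[(E)-3-(trimethylsilyl)acryloyl]-3-hydroxyindene spiro-ketal fused to 9-methoxyphenalen-1-one
Product: 23 2-[(E)-3-(trimethylsilyl)acryloyl]-3-benzyloxyindene spiro-ketal fused to 9-methoxyphenalen-1-one (benzyl on the C15 oxygen)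
Conditions: BnOH, PPh3, DIAD, toluene, 0 °C to rt
Reagents that add atoms: benzyl alcohol, OCc1ccccc1
Why: Mitsunobu O-alkylation of an acidic β-diketone enol: C11 is neopentyl-like next to the spiro carbon, so carbon alkylation is blocked, and the ring oxygen on C15 is the exposed one because the acyl oxygen lies against the ketal; neutral conditions spare the ketal.

Step 16
Reactants: 23 2-[(E)-3-(trimethylsilyl)acryloyl]-3-benzyloxyindene spiro-ketal fused to 9-methoxyphenalen-1-one
Product: 25 O-benzyl 9-O-methyl spiropreussione B (C11 S, C15 R; cis-fused), via dienol 24 (not isolated)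
Conditions: 3,3′-bis(2,4,6-triisopropylphenyl)-BINOL N-triflylphosphoramide (10 mol %; the antipode that gives 25), PhOH (1.2 equiv), CHCl3, 0 °C to rt
Reagents that add atoms: none
Why: The phosphoramide protonates the C12 carbonyl of 23 and stays hydrogen-bonded to the 1-benzyloxy-3-hydroxypentadienyl cation C15–C11–C12–C13–C14, which closes between its oxygen- and aryl-bearing terminus C15 and its silyl-bearing terminus C14 by thermal conrotatory 4π-electrocyclisation. The closest known reaction type is the chiral-Brønsted-acid-catalysed, silicon-directed Nazarov cyclisation of divinyl ketones; with oxygen on the terminus the closure parallels the ring-forming step of the Piancatelli rearrangement. Ring E is closed in this single pericyclic event (formally 5-endo, C14 to C15), so ring-closure rules for polar cyclisations do not apply. The allyl cation that results (C11–C12–C13) is β to silicon, which lowers its energy and lets loss of Me3Si to phenol, with return of the proton, outrun cycloreversion and 1,2-shifts; the C13=C14 bond of dienol 24 is the only one that can form, C15 being quaternary. C15 (R) is set by the sense of conrotation; 23 is achiral and its ketal symmetric, so this sense is dictated by the chiral counter-anion alone. C11 (S) is set when 24 ketonises, protonation occurring on the face that gives the cis-fused diquinane, the only fusion the bicycle can sustain. The selectivity needed is C–C closure over C–O closure, [3,3] shift and ketal opening: the benzyl ether can neither add as a hydroxyl to the enone nor rearrange, it locks the enol so that no aryloxy group is expelled, and the silyl group makes the alkene react at its ipso carbon C14.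

Step 17
Reactants: 25 O-benzyl 9-O-methyl spiropreussione B
Product: 26 spiropreussione B (C11 S, C15 R)
Conditions: BCl3, C6HMe5, CH2Cl2, −78 to −20 °C; then H2O
Reagents that add atoms: none
Why: Lewis-acid ether cleavage: BCl3 chelated by the C1 carbonyl removes the peri methyl group as MeCl and cleaves the benzyl–oxygen bond, the benzyl cation being trapped by pentamethylbenzene; the C15–O bond should not ionise because C15 sits on an electron-poor arene and γ to the enone carbonyl, so both stereocentres persist.

## Compound list

1 | 4-methoxybenzaldehyde | COc1ccc(C=O)cc1 | starting material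
2 | dimethyl succinate | COC(=O)CCC(=O)OC | starting material
3 | (E)-3-(methoxycarbonyl)-4-(4-methoxyphenyl)but-3-enoic acid | COC(=O)/C(=C/c1ccc(OC)cc1)CC(=O)O | intermediate
4 | methyl 4-hydroxy-6-methoxy-2-naphthoate | COC(=O)c1cc(O)c2cc(OC)ccc2c1 | intermediate
5 | methyl 4-acetoxy-6-methoxy-2-naphthoate | COC(=O)c1cc(OC(C)=O)c2cc(OC)ccc2c1 | intermediate
6 | methyl 1-chloro-4-hydroxy-6-methoxy-2-naphthoate | COC(=O)c1cc(O)c2cc(OC)ccc2c1Cl | intermediate
7 | methyl 1-chloro-6-methoxy-4-(trifluoromethanesulfonyloxy)-2-naphthoate | COC(=O)c1cc(OS(=O)(=O)C(F)(F)F)c2cc(OC)ccc2c1Cl | intermediate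
8 | 2-cyanoethylzinc bromide | N#CCC[Zn]Br | starting material
9 | methyl 1-chloro-4-(2-cyanoethyl)-6-methoxy-2-naphthoate | COC(=O)c1cc(CCC#N)c2cc(OC)ccc2c1Cl | intermediate
10 | methyl 6-chloro-1-iminio-9-methoxy-2,3-dihydro-1H-phenalene-5-carboxylate triflate | [NH2+]=C1CCc2cc(C(=O)OC)c(Cl)c3ccc(OC)c1c23.[O-]S(=O)(=O)C(F)(F)F | intermediate
11 | methyl 6-chloro-9-methoxy-1-oxo-2,3-dihydro-1H-phenalene-5-carboxylate | O=C1CCc2cc(C(=O)OC)c(Cl)c3ccc(OC)c1c23 | intermediate
12 | methyl 6-chloro-9-methoxy-1-oxo-1H-phenalene-5-carboxylate | O=C1C=Cc2cc(C(=O)OC)c(Cl)c3ccc(OC)c1c23 | intermediate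
13 | (E)-3-(trimethylsilyl)prop-2-en-1-ol | OC/C=C/[Si](C)(C)C | starting material
14 | (E)-3-(trimethylsilyl)prop-2-enal | O=C/C=C/[Si](C)(C)C | intermediate
15 | ethynylmagnesium bromide | C#C[Mg]Br | starting material
16 | rac-(E)-1-(trimethylsilyl)pent-1-en-4-yn-3-ol | C#CC(O)/C=C/[Si](C)(C)C | intermediate
17 | methyl 6-[(E)-3-hydroxy-5-(trimethylsilyl)pent-4-en-1-yn-1-yl]-9-methoxy-1-oxo-1H-phenalene-5-carboxylate (racemic) | O=C1C=Cc2cc(C(=O)OC)c(C#CC(O)/C=C/[Si](C)(C)C)c3ccc(OC)c1c23 | intermediate
18 | methyl 9-methoxy-1-oxo-6-[(E)-3-oxo-5-(trimethylsilyl)pent-4-en-1-yn-1-yl]-1H-phenalene-5-carboxylate | O=C1C=Cc2cc(C(=O)OC)c(C#CC(=O)/C=C/[Si](C)(C)C)c3ccc(OC)c1c23 | intermediate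
19 | naphthalene-1,8-diol | Oc1cccc2cccc(O)c12 | starting material
20 | methyl 6-[1-(8-hydroxynaphthalen-1-yloxy)-3-oxo-5-(trimethylsilyl)penta-1,4-dien-1-yl]-9-methoxy-1-oxo-1H-phenalene-5-carboxylate (enol ether geometry not fixed) | O=C1C=Cc2cc(C(=O)OC)c(C(Oc4cccc5cccc(O)c45)=CC(=O)/C=C/[Si](C)(C)C)c3ccc(OC)c1c23 | intermediate
21 | methyl 9-methoxy-1-oxo-6-{2-[(E)-2-oxo-4-(trimethylsilyl)but-3-en-1-yl]naphtho[1,8-de][1,3]dioxin-2-yl}-1H-phenalene-5-carboxylate | O=C1C=Cc2cc(C(=O)OC)c(C4(CC(=O)/C=C/[Si](C)(C)C)Oc5cccc6cccc(O4)c56)c3ccc(OC)c1c23 | intermediate
22 | 2-[(E)-3-(trimethylsilyl)acryloyl]-3-hydroxyindene spiro-ketal fused to 9-methoxyphenalen-1-one (enol of the β-diketone) | O=C1C=Cc2cc3c(c4ccc(OC)c1c24)C1(Oc2cccc4cccc(c24)O1)C(C(=O)/C=C/[Si](C)(C)C)=C3O | intermediate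
23 | 2-[(E)-3-(trimethylsilyl)acryloyl]-3-benzyloxyindene spiro-ketal fused to 9-methoxyphenalen-1-one | O=C1C=Cc2cc3c(c4ccc(OC)c1c24)C1(Oc2cccc4cccc(c24)O1)C(C(=O)/C=C/[Si](C)(C)C)=C3OCc1ccccc1 | intermediate
24 | dienol C11=C12(OH)–C13=C14 with the C15 benzyl ether configured as in 25 | O=C1C=Cc2cc3c(c4ccc(OC)c1c24)C1(Oc2cccc4cccc(c24)O1)C1=C(O)C=C[C@]31OCc1ccccc1 | intermediate
25 | O-benzyl 9-O-methyl spiropreussione B (C11 S, C15 R) | O=C1C=Cc2cc3c(c4ccc(OC)c1c24)C1(Oc2cccc4cccc(c24)O1)[C@@H]1C(=O)C=C[C@]31OCc1ccccc1 | intermediate
26 | spiropreussione B (C11 S, C15 R) | O=C1C=Cc2cc3c(c4ccc(O)c1c24)C1(Oc2cccc4cccc(c24)O1)[C@@H]1C(=O)C=C[C@]31O | target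

## Step count and least certain steps

Total step count: 17. Longest linear sequence: 15 (steps 1–8 and 11–17); steps 9 and 10 form the side branch.

**Step 16 (key step).** The benzyloxy-stabilised pentadienyl cation may close too slowly, so that protodesilylation, loss of the benzyl group or acid opening of the ketal compete. The phenalenone carbonyl may also bind the catalyst and erode control over the sense of conrotation. Fallback: from 23, cyclisation with a stronger achiral acid (Tf2NH, 10 mol %, PhOH, CH2Cl2, −40 to 0 °C) should give racemic O-benzyl 9-O-methyl spiropreussione B F1. Separation of the enantiomers by preparative chromatography on a chiral stationary phase returns the route at 25; stereocontrol changes from catalyst control to resolution.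

**Step 13.** The second conjugate addition may stall at 20 because C10 is congested, or the aryloxide may exchange the C9 methoxy group. Fallback: from 18, NaOMe (cat.) in MeOH should add two molecules of methanol to the ynone and give the dimethyl ketal F2. Acid-catalysed exchange with 19 (camphorsulfonic acid, toluene, removal of MeOH), an oxocarbenium route instead of an anionic one, returns the route at 21.

**Step 14.** The C11 enolate may expel an aryloxide and open the dioxine ring faster than it attacks the ester. Fallback: the order of ketalisation and ring closure is reversed. From 18 by way of the dimethyl ketal F2, the same Claisen conditions should give the 3,3-dimethoxy β-diketone F3, methoxide being a far poorer leaving group. Acid-catalysed exchange of F3 with 19 then returns the route at 22.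

**Step 15.** Alkylation may occur on the acyl oxygen or on carbon, or the Mitsunobu betaine may open the ketal. Fallback: from 22, iPr3SiOTf and Et3N should give the triisopropylsilyl enol ether F4. Silylation occurs on oxygen only, and either O-silyl isomer gives the same dioxygenated cation on protonation. The chiral-acid cyclisation of step 16 followed by Bu4NF should give 9-O-methyl spiropreussione B F5, and MgI2 in Et2O/toluene removes the chelated methyl group, returning the route at 26.

**Step 17.** The Lewis acid may open the naphthodioxine ketal or cleave only one ether cleanly. Fallback: from 22, a Mitsunobu reaction with 2-naphthylmethanol should give the 2-naphthylmethyl enol ether F6. The cyclisation of step 16 then gives O-(2-naphthylmethyl) 9-O-methyl spiropreussione B F7, and MgI2 cleaves the methyl ether to O-(2-naphthylmethyl) spiropreussione B F8. DDQ in wet CH2Cl2 removes the arylmethyl group oxidatively and returns the route at 26 without a boron halide.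

## Further compounds

F1 | step 16 | racemic O-benzyl 9-O-methyl spiropreussione B (25 and its mirror image) | O=C1C=Cc2cc3c(c4ccc(OC)c1c24)C1(Oc2cccc4cccc(c24)O1)[C@@H]1C(=O)C=C[C@]31OCc1ccccc1.O=C1C=Cc2cc3c(c4ccc(OC)c1c24)C1(Oc2cccc4cccc(c24)O1)[C@H]1C(=O)C=C[C@@]31OCc1ccccc1
F2 | step 13 | methyl 6-[(E)-1,1-dimethoxy-3-oxo-5-(trimethylsilyl)pent-4-en-1-yl]-9-methoxy-1-oxo-1H-phenalene-5-carboxylate | O=C1C=Cc2cc(C(=O)OC)c(C(OC)(OC)CC(=O)/C=C/[Si](C)(C)C)c3ccc(OC)c1c23
F3 | step 14 | 2-[(E)-3-(trimethylsilyl)acryloyl]-3-hydroxy-1,1-dimethoxyindene fused to 9-methoxyphenalen-1-one | O=C1C=Cc2cc3c(c4ccc(OC)c1c24)C(OC)(OC)C(C(=O)/C=C/[Si](C)(C)C)=C3O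
F4 | step 15 | triisopropylsilyl enol ether of 22 | O=C1C=Cc2cc3c(c4ccc(OC)c1c24)C1(Oc2cccc4cccc(c24)O1)C(C(=O)/C=C/[Si](C)(C)C)=C3O[Si](C(C)C)(C(C)C)C(C)C
F5 | step 15 | 9-O-methyl spiropreussione B | O=C1C=Cc2cc3c(c4ccc(OC)c1c24)C1(Oc2cccc4cccc(c24)O1)[C@@H]1C(=O)C=C[C@]31O
F6 | step 17 | 2-naphthylmethyl enol ether of 22 | O=C1C=Cc2cc3c(c4ccc(OC)c1c24)C1(Oc2cccc4cccc(c24)O1)C(C(=O)/C=C/[Si](C)(C)C)=C3OCc1ccc2ccccc2c1
F7 | step 17 | O-(2-naphthylmethyl) 9-O-methyl spiropreussione B | O=C1C=Cc2cc3c(c4ccc(OC)c1c24)C1(Oc2cccc4cccc(c24)O1)[C@@H]1C(=O)C=C[C@]31OCc1ccc2ccccc2c1
F8 | step 17 | O-(2-naphthylmethyl) spiropreussione B | O=C1C=Cc2cc3c(c4ccc(O)c1c24)C1(Oc2cccc4cccc(c24)O1)[C@@H]1C(=O)C=C[C@]31OCc1ccc2ccccc2c1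
A1 | alternative 1 | allylic alcohol with the C11=C15 ring-fusion alkene | COc1ccc2c(c1)ccc1c2C2(Oc3cccc4cccc(c34)O2)C2=C1CC[C@@H]2O
A2 | alternative 1 | syn epoxy alcohol | COc1ccc2c(c1)ccc1c2C2(Oc3cccc4cccc(c34)O2)[C@]23O[C@@]13CC[C@@H]2O
A3 | alternative 2 | furyl dienynone | CC(=O)C#C/C(CO[Si](C)(C)C(C)(C)C)=C\C1=C(c2ccco2)C2(Oc3cccc4cccc(c34)O2)[C@@H]2C(=O)C=C[C@]12O
A4 | alternative 2 | 1-acetyl-2-naphthol with a peri silyloxymethyl group | CC(=O)c1c(O)ccc2c1c(CO[Si](C)(C)C(C)(C)C)cc1c2C2(Oc3cccc4cccc(c34)O2)[C@@H]2C(=O)C=C[C@]12O
A5 | alternative 3 | dienyne | O=C1CCC(=C)c2c(C(=C)C3(Oc4cccc5cccc(c45)O3)[C@@H]3C(=O)C=C[C@@]3(C#C)O[Si](C)(C)C)ccc(OC)c12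
A6 | alternative 3 | O-trimethylsilyl 2,3-dihydro-9-O-methyl spiropreussione B | O=C1CCc2cc3c(c4ccc(OC)c1c24)C1(Oc2cccc4cccc(c24)O1)[C@@H]1C(=O)C=C[C@]31O[Si](C)(C)C
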